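A direct plan would set C2 and C3 first, by an auxiliary-controlled anti glycolate aldol on the ring B aldehyde A1, would acylate a prenylated diketo ester trianion with the derived Weinreb amide A2, would close ring C as the dihydropyranone A3 and would only then fold ring A by a Claisen condensation. Its weakest steps would be:
- the trianion acylation, because an excess of polyanion meets an α-alkoxy amide that can enolize and eliminate;
- the last, base-mediated Claisen aromatization, because the acidic C3–H beside O1 invites epimerization and ring opening;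
- the titanium tetrachloride aldol, because excess strong Lewis acid sits beside acetals and geranyl alkenes.

**New strategy.** The route rests on a three-component, vicinal arylation–oxygenation of the C2=C3 bond of ring C. The flat, achiral chromone 8, which already holds rings A and C and the C6 prenyl group, would take up the ring B aryl group at C2 from an arylzinc under a chiral monovalent rhodium catalyst, and the silyl enol ether thus formed would take up oxygen at C3 in the same operation. One step would so form the C2–C1′ and C3–O bonds and both stereocentres, using C2 as the electrophilic and C3 as the latent nucleophilic carbon of the vinylogous ester O1–C2=C3–C4=O. Polyanion acylation, late base-mediated aromatization and auxiliary aldol all disappear; ring A is aromatic throughout.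

Key step: step 8

Assumption: aryl transfer from the (S)-BINAP rhodium complex is taken to follow the facial sense known for cyclohex-2-enone and 2,3-dihydro-4-pyridones, which corresponds to 2S at the flavanone stage; if the sense were reversed, (R)-BINAP would be used.

Geranyl stands for (2E)-3,7-dimethylocta-2,6-dienyl throughout.

Step 1
Reactants: 1 2-methylbut-3-en-2-ol
Product: 2 tert-butyl 2-methylbut-3-en-2-yl carbonate
Conditions: n-BuLi (1.05 equiv), THF, 0 °C; Boc2O (1.1 equiv), 0 → 23 °C; H2O
Reagents that add atoms: di-tert-butyl dicarbonate, CC(C)(C)OC(=O)OC(=O)OC(C)(C)C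
Why: O-acylation of the lithium alkoxide of the tertiary allylic alcohol (alkoxycarbonylation) should give the mixed carbonate, the usual precursor of a 1,1-dimethylallyl palladium electrophile.

Step 2
Reactants: 3 5,7-dihydroxy-4H-chromen-4-one
Product: 4 5-hydroxy-7-(methoxymethoxy)-4H-chromen-4-one
Conditions: MOMCl (1.1 equiv), i-Pr2NEt (1.5 equiv), CH2Cl2/DMF, 0 → 23 °C
Reagents that add atoms: chloromethyl methyl ether, COCCl
Why: Williamson-type O-alkylation should be selective for the more acidic, unhindered 7-OH, because the 5-OH is held in a hydrogen bond to the C4 carbonyl.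

Step 3
Reactants: 4 5-hydroxy-7-(methoxymethoxy)-4H-chromen-4-one; 2 tert-butyl 2-methylbut-3-en-2-yl carbonate
Product: 5 7-(methoxymethoxy)-5-[(2-methylbut-3-en-2-yl)oxy]-4H-chromen-4-one
Conditions: 2 (1.5 equiv), Pd(PPh3)4 (3 mol %), THF, 0 → 23 °C
Reagents that add atoms: none
Why: In this Tsuji–Trost O-allylation zerovalent palladium ionizes the carbonate with loss of CO2, the tert-butoxide set free deprotonates the 5-OH, and the phenoxide should attack the more substituted terminus of the 1,1-dimethyl-π-allyl palladium complex under kinetic control to give the tertiary ether.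

Step 4
Reactants: 5 7-(methoxymethoxy)-5-[(2-methylbut-3-en-2-yl)oxy]-4H-chromen-4-one
Product: 7 5-hydroxy-7-(methoxymethoxy)-6-(3-methylbut-2-enyl)-4H-chromen-4-one, via Claisen dienone 6 (not isolated)
Conditions: toluene, 110 °C, sealed tube
Reagents that add atoms: none
Why: In this aromatic Claisen rearrangement ([3,3]-sigmatropic shift) C6 is the only ortho carbon of O5 that carries hydrogen (the other is the ring-fusion carbon C4a), the allyl inversion turns the 1,1-dimethylallyl group into the 3-methylbut-2-enyl group, and dienone 6 tautomerizes to the chelated phenol, so the prenyl group should end at C6 without a regioisomer.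

Step 5
Reactants: 7 5-hydroxy-7-(methoxymethoxy)-6-(3-methylbut-2-enyl)-4H-chromen-4-one
Product: 8 5,7-bis(methoxymethoxy)-6-(3-methylbut-2-enyl)-4H-chromen-4-one
Conditions: NaH (1.5 equiv), DMF, 0 °C; MOMCl (1.3 equiv), 0 → 23 °C
Reagents that add atoms: chloromethyl methyl ether, COCCl
Why: Williamson O-alkylation of the sodium phenoxide should mask the chelated 5-OH, so that no acidic proton meets the arylzinc reagent of step 8.

Step 6
Reactants: 9 resorcinol
Product: 10 1,3-bis(methoxymethoxy)benzene
Conditions: NaH (2.4 equiv), DMF, 0 °C; MOMCl (2.3 equiv), 0 → 23 °C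
Reagents that add atoms: chloromethyl methyl ether, COCCl
Why: Williamson-type O-alkylation of the bis-phenoxide should give the bis-acetal whose two oxygens direct the metalations of steps 7 and 8.

Step 7
Reactants: 10 1,3-bis(methoxymethoxy)benzene; 11 geranyl bromide
Product: 13 2-geranyl-1,3-bis(methoxymethoxy)benzene, via 2-lithio arene 12 (not isolated)
Conditions: n-BuLi (1.1 equiv), THF, 0 °C; CuI (10 mol %), then 11, −78 → 23 °C
Reagents that add atoms: none
Why: Directed ortho-metalation at C2 between both MOM ethers, followed by copper-catalysed SN2 allylic substitution at the primary carbon of geranyl bromide, should give the C-geranyl arene with the E alkene intact.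

Step 8
Reactants: 13 2-geranyl-1,3-bis(methoxymethoxy)benzene; 8 5,7-bis(methoxymethoxy)-6-(3-methylbut-2-enyl)-4H-chromen-4-one
Product: 18 (2R,3R)-2-[3-geranyl-2,4-bis(methoxymethoxy)phenyl]-3-hydroxy-5,7-bis(methoxymethoxy)-6-(3-methylbut-2-enyl)chroman-4-one, via aryllithium 14 (not isolated), via arylzinc chloride 15 (not isolated), via silyl enol ether 16 (not isolated), via silyloxy epoxide 17 (not isolated)
Conditions: 13 (1.6 equiv), n-BuLi (1.5 equiv), THF, 0 °C; ZnCl2 (1.6 equiv), −78 → 0 °C; then 8 (1.0 equiv), Me3SiCl (1.6 equiv), [RhCl((S)-binap)]2 (3 mol % Rh), THF, 20 °C; pentane, filtration under Ar, evaporation; dimethyldioxirane (1.05 equiv), acetone/CH2Cl2, −78 °C; 1 M aq citric acid, THF, 0 °C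
Reagents that add atoms: dimethyldioxirane, CC1(C)OO1
Why: Directed ortho-lithiation of 13 next to one MOM ether (the two free ortho positions are equivalent) and transmetalation give arylzinc chloride 15, whose aryl group passes to the BINAP-bound monovalent rhodium chloride; the aryl–rhodium species adds across C2=C3 of chromone 8 (1,4-carbometalation) and Me3SiCl turns the resulting oxa-π-allyl rhodium enolate into silyl enol ether 16 with return of the rhodium chloride, so that the enolate never opens ring C by E1cB loss of the O1 phenoxide. The closest known reactions are the rhodium/BINAP-catalysed asymmetric 1,4-additions of arylzinc chlorides in the presence of Me3SiCl to 2,3-dihydro-4-pyridones and 4-quinolones, the rhodium-catalysed asymmetric additions of arylboronic acids to chromones, and the Rubottom oxidation of flavanone silyl enol ethers. No ring of the core is closed (rings A and C are present in 8; the oxirane of 17 is formed by concerted oxygen transfer and opened again on work-up). C2 is set by the catalyst, the (S)-ligand presenting one enantioface of the planar chromone to the migrating aryl group; C3 is set by the substrate, because the pseudoaxial C2 aryl group of 16 shields one face of C3=C4 and dimethyldioxirane delivers oxygen to the other, which gives the 2,3-trans (2R,3R) arrangement, also the thermodynamically preferred one. The step needs 1,4- over 1,2-addition (secured by the soft aryl–rhodium nucleophile), silylation faster than ring opening (secured by Me3SiCl in excess), and oxygen transfer to C3=C4 in preference to the three trisubstituted alkenes (secured by the far higher nucleophilicity of a silyl enol ether conjugated to the trioxygenated ring A, one equivalent of oxidant and −78 °C).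

Step 9
Reactants: 18 (2R,3R)-2-[3-geranyl-2,4-bis(methoxymethoxy)phenyl]-3-hydroxy-5,7-bis(methoxymethoxy)-6-(3-methylbut-2-enyl)chroman-4-one
Product: 19 (2R,3R)-2-[3-geranyl-2,4-dihydroxyphenyl]-3,5,7-trihydroxy-6-(3-methylbut-2-enyl)chroman-4-one
Conditions: 3 M aq HCl/MeOH (1:4), 23 → 40 °C
Reagents that add atoms: none
Why: Acid-catalysed transacetalization in methanol should cleave the four aryl MOM ethers without breaking C2–O1 or C3–O, since the C4 carbonyl lowers the basicity of O1, and the trans 2R,3R arrangement is the thermodynamic one if C2 should epimerize.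

**Compound list**

1 | 2-methylbut-3-en-2-ol | C=CC(C)(C)O | starting material
2 | tert-butyl 2-methylbut-3-en-2-yl carbonate | C=CC(C)(C)OC(=O)OC(C)(C)C | intermediate
3 | 5,7-dihydroxy-4H-chromen-4-one | O=c1ccoc2cc(O)cc(O)c12 | starting material
4 | 5-hydroxy-7-(methoxymethoxy)-4H-chromen-4-one | O=c1ccoc2cc(OCOC)cc(O)c12 | intermediate
5 | 7-(methoxymethoxy)-5-[(2-methylbut-3-en-2-yl)oxy]-4H-chromen-4-one | O=c1ccoc2cc(OCOC)cc(OC(C)(C)C=C)c12 | intermediate
6 | 7-(methoxymethoxy)-6-(3-methylbut-2-enyl)-4H-chromene-4,5(6H)-dione (Claisen dienone, racemic at C6) | O=C1C=COC2=C1C(=O)C(CC=C(C)C)C(OCOC)=C2 | intermediate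
7 | 5-hydroxy-7-(methoxymethoxy)-6-(3-methylbut-2-enyl)-4H-chromen-4-one | O=c1ccoc2cc(OCOC)c(CC=C(C)C)c(O)c12 | intermediate
8 | 5,7-bis(methoxymethoxy)-6-(3-methylbut-2-enyl)-4H-chromen-4-one | O=c1ccoc2cc(OCOC)c(CC=C(C)C)c(OCOC)c12 | intermediate
9 | resorcinol | Oc1cccc(O)c1 | starting material
10 | 1,3-bis(methoxymethoxy)benzene | COCOc1cccc(OCOC)c1 | intermediate
11 | geranyl bromide | CC(C)=CCC/C(C)=C/CBr | starting material
12 | 2-lithio-1,3-bis(methoxymethoxy)benzene | [Li]c1c(OCOC)cccc1OCOC | intermediate
13 | 2-[(2E)-3,7-dimethylocta-2,6-dienyl]-1,3-bis(methoxymethoxy)benzene | CC(C)=CCC/C(C)=C/Cc1c(OCOC)cccc1OCOC | intermediate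
14 | [3-geranyl-2,4-bis(methoxymethoxy)phenyl]lithium | CC(C)=CCC/C(C)=C/Cc1c(OCOC)ccc([Li])c1OCOC | intermediate
15 | chloro[3-geranyl-2,4-bis(methoxymethoxy)phenyl]zinc | CC(C)=CCC/C(C)=C/Cc1c(OCOC)ccc([Zn]Cl)c1OCOC | intermediate
16 | (2S)-2-[3-geranyl-2,4-bis(methoxymethoxy)phenyl]-5,7-bis(methoxymethoxy)-6-(3-methylbut-2-enyl)-4-(trimethylsilyloxy)-2H-chromene | CC(C)=CCC/C(C)=C/Cc1c(OCOC)ccc([C@H]2Oc3cc(OCOC)c(CC=C(C)C)c(OCOC)c3C(O[Si](C)(C)C)=C2)c1OCOC | intermediate
17 | (2R,3R,4R)-3,4-epoxy-2-[3-geranyl-2,4-bis(methoxymethoxy)phenyl]-5,7-bis(methoxymethoxy)-6-(3-methylbut-2-enyl)-4-(trimethylsilyloxy)chroman (oxirane oxygen trans to the aryl group) | CC(C)=CCC/C(C)=C/Cc1c(OCOC)ccc([C@H]2Oc3cc(OCOC)c(CC=C(C)C)c(OCOC)c3[C@@]4(O[Si](C)(C)C)[C@@H]2O4)c1OCOC | intermediate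
18 | (2R,3R)-2-[3-geranyl-2,4-bis(methoxymethoxy)phenyl]-3-hydroxy-5,7-bis(methoxymethoxy)-6-(3-methylbut-2-enyl)chroman-4-one | CC(C)=CCC/C(C)=C/Cc1c(OCOC)ccc([C@H]2Oc3cc(OCOC)c(CC=C(C)C)c(OCOC)c3C(=O)[C@@H]2O)c1OCOC | intermediate
19 | (2R,3R)-2-[3-[(2E)-3,7-dimethylocta-2,6-dienyl]-2,4-dihydroxyphenyl]-3,5,7-trihydroxy-6-(3-methylbut-2-enyl)chroman-4-one | CC(C)=CCC/C(C)=C/Cc1c(O)ccc([C@H]2Oc3cc(O)c(CC=C(C)C)c(O)c3C(=O)[C@@H]2O)c1O | target

**Count and risks**

Total steps: 9. Longest linear sequence: 6 steps (steps 2, 3, 4, 5, 8, 9).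

The three steps most likely to fail:

Step 8 (key step). Oxygen transfer may also reach the prenyl or geranyl double bonds. A MOM group may be lost to Me3SiCl/ZnCl2. Aryl transfer from the ortho-substituted arylzinc may be slow, with erosion of enantioselectivity. The fallback sets out from 13 and 8 and is stepwise. Lithiation of 13 as before and quenching with B(Oi-Pr)3 and dilute acid would give [3-geranyl-2,4-bis(methoxymethoxy)phenyl]boronic acid F1. Palladium-catalysed asymmetric conjugate addition of F1 to 8 (Pd(OCOCF3)2, the enantiomer of the pyridine-oxazoline ligand t-BuPyOX that gives 2S, NH4PF6, water, 1,2-dichloroethane, 60 °C) would give, after protonation of the palladium enolate, the isolated (2S)-2-[3-geranyl-2,4-bis(methoxymethoxy)phenyl]-5,7-bis(methoxymethoxy)-6-(3-methylbut-2-enyl)chroman-4-one F2. Its lithium enolate (LiN(SiMe3)2, THF, −78 °C) would be hydroxylated by 2-(phenylsulfonyl)-3-phenyloxaziridine, an oxidant that leaves isolated alkenes untouched, from the face anti to the aryl group. The route is rejoined at 18.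

Step 3 (and with it step 4). The chelated, peri-hindered 5-OH may fail to attack the tertiary allyl terminus, giving no reaction or the linear O-prenyl ether, or the tertiary ether may lose isoprene on heating instead of rearranging. The fallback sets out from 4. O-Allylation (allyl bromide, K2CO3, DMF, 60 °C) would give 5-(allyloxy)-7-(methoxymethoxy)-4H-chromen-4-one F3. Thermal Claisen rearrangement (N,N-diethylaniline, 190 °C) would give 6-allyl-5-hydroxy-7-(methoxymethoxy)-4H-chromen-4-one F4. Olefin cross-metathesis with 2-methylbut-2-ene (second-generation Grubbs catalyst, CH2Cl2, 40 °C) would turn the allyl into the prenyl group. The route is rejoined at 7.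

Step 9. The freed 5-, 7-, 2′- or 4′-hydroxyl groups may add under acid to the neighbouring prenyl or geranyl double bond (chroman formation), or methanol may cleave the benzylic C2–O1 bond. The fallback sets out from 18 and avoids protic acid. The acetals would be exchanged for silyl ethers (Et3SiOTf, 2,2′-bipyridyl, CH2Cl2, 0 °C), which also silylates the 3-OH, to give (2R,3R)-2-[3-geranyl-2,4-bis(triethylsilyloxy)phenyl]-6-(3-methylbut-2-enyl)-3,5,7-tris(triethylsilyloxy)chroman-4-one F5. Buffered fluoride (HF·pyridine, pyridine, THF, 0 °C) would then free all five hydroxyl groups. The route is rejoined at 19.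

**Further compounds**

F1 | step 8 | [3-geranyl-2,4-bis(methoxymethoxy)phenyl]boronic acid | CC(C)=CCC/C(C)=C/Cc1c(OCOC)ccc(B(O)O)c1OCOC
F2 | step 8 | (2S)-2-[3-geranyl-2,4-bis(methoxymethoxy)phenyl]-5,7-bis(methoxymethoxy)-6-(3-methylbut-2-enyl)chroman-4-one | CC(C)=CCC/C(C)=C/Cc1c(OCOC)ccc([C@H]2Oc3cc(OCOC)c(CC=C(C)C)c(OCOC)c3C(=O)C2)c1OCOC
F3 | step 3 | 5-(allyloxy)-7-(methoxymethoxy)-4H-chromen-4-one | O=c1ccoc2cc(OCOC)cc(OCC=C)c12
F4 | step 3 | 6-allyl-5-hydroxy-7-(methoxymethoxy)-4H-chromen-4-one | O=c1ccoc2cc(OCOC)c(CC=C)c(O)c12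
F5 | step 9 | (2R,3R)-2-[3-geranyl-2,4-bis(triethylsilyloxy)phenyl]-6-(3-methylbut-2-enyl)-3,5,7-tris(triethylsilyloxy)chroman-4-one | CC(C)=CCC/C(C)=C/Cc1c(O[Si](CC)(CC)CC)ccc([C@H]2Oc3cc(O[Si](CC)(CC)CC)c(CC=C(C)C)c(O[Si](CC)(CC)CC)c3C(=O)[C@@H]2O[Si](CC)(CC)CC)c1O[Si](CC)(CC)CC
A1 | direct plan | 3-[(2E)-3,7-dimethylocta-2,6-dienyl]-2,4-bis(methoxymethoxy)benzaldehyde | CC(C)=CCC/C(C)=C/Cc1c(OCOC)ccc(C=O)c1OCOC
A2 | direct plan | (2R,3R)-2-(allyloxy)-3-[3-geranyl-2,4-bis(methoxymethoxy)phenyl]-N-methoxy-N-methyl-3-(triethylsilyloxy)propanamide | CC(C)=CCC/C(C)=C/Cc1c(OCOC)ccc([C@@H](O[Si](CC)(CC)CC)[C@@H](OCC=C)C(=O)N(C)OC)c1OCOC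
A3 | direct plan | methyl 4-[(2R,3R)-3-(allyloxy)-2-[3-geranyl-2,4-bis(methoxymethoxy)phenyl]-4-oxo-3,4-dihydro-2H-pyran-6-yl]-2-(3-methylbut-2-enyl)-3-oxobutanoate | CC(C)=CCC/C(C)=C/Cc1c(OCOC)ccc([C@H]2OC(CC(=O)C(CC=C(C)C)C(=O)OC)=CC(=O)[C@@H]2OCC=C)c1OCOC
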